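**Blind spot.** I cannot stop a flask on a peak that no earlier run was read at: the readings jump from 0.0625 d to 0.208 d. The decision is when to stop this flask, and whether its charges stay.

| flask | substrate | partner A | partner B | remark | time |
|---|---|---|---|---|---|
| cedar | 0.050 M | 1.1 equiv | 3 equiv | run made earlier |  |
| maple | 0.20 M | 1.1 equiv | 3 equiv | run made earlier |  |
| oak | 0.10 M | 1.1 equiv | 6 equiv | run made earlier |  |
| flask | 0.10 M | 1.10 equiv | 3.00 equiv |  | 12 d |

- cedar (time / d: open intermediate / %, target / %): 0.0625: 14.4, 0; 0.208: 19.7, 1.0; 0.625: 7.7, 0; 2.50: 1.8, 0; 8.00: 0, 0.9
- maple (time / d: open intermediate / %, target / %): 0.0625: 38.4, 2.1; 0.208: 28.9, 0; 0.625: 3.4, 1.4; 2.50: 0, 0.9; 8.00: 1.1, 1.2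
- oak (time / d: open intermediate / %, target / %): 0.0625: 39.4, 0.4; 0.208: 31.7, 0; 0.625: 2.9, 0.3; 2.50: 0.5, 0; 8.00: 0, 0

(readings scatter by 1 percentage point)

- time up to 12 d at which open intermediate stands highest
- the amount of open intermediate, in percent of the substrate charged, at that time
- earliest time at which at least nineteen twentieths of that best amount are there, in d
- latest time at which they still are, in d

- what was read earlier has a scatter of 1 percentage point, one standard deviation

**Two falls.** Maple and oak read alike with their substrate differing twice over, at equal partner B, so I take partner B in excess to set how fast substrate opens: a pseudo-first-order step. Open intermediate is made and lost in series, and a late fall follows the slower step. Between 0.208 d and 0.625 d, maple and oak together fall with a half-life of 0.128 d, cedar with 0.308 d. I read the first as loss and the second as cedar's formation.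

**Race ratio.** The flask has twice cedar's partner B, so I expect a formation half-life of 0.154 d. Loss half-life over formation half-life gives 0.830, the race ratio. With partner B taken as constant, the peak fraction is this ratio raised to the power 1/(1 − ratio): 33.4 % at 0.202 d. I keep the charges and plan to stop there, not after days.

**The forecast.** It holds that “formation is first order in B and loss is independent of B” and gives 31 % at 0.155 d, with the window from 0.11 d to 0.21 d. Its time is earlier than mine, its peak lower.

**The result.** The flask stands highest at 0.136 d with 29.4 %, its window running from 0.0959 d to 0.188 d, inside the forecast's margins.

    substrate + partner B → open intermediate (k = 0.860 /M/h)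
    open intermediate → side product (k = 0.330 /h)
    2 second intermediate → homo product (k = 0.150 /M/h)
    open intermediate + second intermediate → target (k = 0.150 /M/h)
    partner B + partner A → second intermediate (k = 0.0890 /M/h)

**The race.** In the flask, substrate and partner B form open intermediate with a half-life of 0.11 d as charged, while its step to side product has a shorter one of 0.088 d, which puts the race ratio below one. The neighbour flask, with 5.10 equiv of partner B, lifts my ratio to 1.41, the rule turns that into 43.3 %, and that flask stands highest at 39.8 %.

The data are simulated on assumed constants, noise included.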